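The readings come from a simulation for an exercise; the scatter is artificial.

Blue holds 14 mM of substrate but 7.00 mM of partner. If each product takes one partner, partner is the limiting reagent. The product then has a ceiling F, the partner charge over the substrate charge: 50.0% in blue and 71.4% in ochre.

| setting | eta | delta | ochre | blue |
|---|---|---|---|---|
| substrate | 21 mM | 7 mM | 14 mM | 14 mM |
| partner | 7 mM | 7 mM | 10.0 mM | 7.00 mM |
| free catalyst | 20 µM | 20 µM | 80 µM | 20 µM |
| temperature | 80 °C | 80 °C | 65 °C | 80 °C |
| remark | run made earlier | run made earlier |  |  |
| time |  |  | 3.0 min | 3.0 min |

- eta (time / s: product / %, substrate / %): 10.0: 3, 96; 20.0: 4, 97; 30.0: 10, 96; 40.0: 9, 89; 50.0: 10, 87; 60.0: 15, 88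
- delta (time / s: product / %, substrate / %): 10.0: 4, 96; 20.0: 6, 94; 30.0: 10, 90; 40.0: 14, 86; 50.0: 14, 85; 60.0: 19, 84

(readings scatter by 1.5 percentage points)

- the earlier runs do not show what temperature does; that part of a forecast is a guess
- no earlier run changes the charge of free catalyst; that part of a forecast is a guess

1. which of the two ends with the higher amount of product, in percent of the substrate charged ("neither" if they lie within 2 percentage points) (ochre / blue / neither)
2. product at the end, in percent of the substrate charged, ochre
3. product at the end, in percent of the substrate charged, blue

We read the product rate from the last reading of each run: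

r(eta) = 0.0525 mM/s, r(delta) = 0.0222 mM/s

Blue's substrate lies between those two charges, so we take their mean, r = 0.0373 mM/s. It is a reading and carries their scatter.

Now the ladder for blue, fastest first. The catalyst charge over r gives a turnover time of 0.536 s, much shorter than the first reading at 10.0 s. So we follow partner and product and leave the catalyst cycle aside.

Next comes the partner lifetime τ, the time the partner charge lasts at the early rate:

τ = partner charge / r = 187 s

That is close to the asked 3.0 min. Slowest is the same reckoning for substrate, 375 s, which is longer. So in blue we expect partner to run down first. We assume the rate follows the partner left, which gives the product P, in percent of the substrate charged, at time t: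

P = F × (1 − exp(−t/τ)) = 30.9%

For ochre the temperature and catalyst effects are guesses, so we give no figure. We bet on ochre for its higher ceiling.

The forecast says ochre, with 45% for ochre and 33% for blue. Our blue figure is lower. On ochre it says: “Ochre is a guess: four times the catalyst, offset by about a threefold loss from 15 °C cooler, with more partner.”

    partner + free catalyst → catalyst intermediate A (k = 2470 /M/s, Ea = 42.0 kJ/mol)
    catalyst intermediate A ⇌ by-product + catalyst intermediate B (K = 0.637 M, k = 138 /s, Ea = 78.0 kJ/mol, ΔH = 16.0 kJ/mol)
    substrate + catalyst intermediate B ⇌ catalyst intermediate C (K = 940 /M, k = 186 /M/s, Ea = 49.0 kJ/mol, ΔH = −59.0 kJ/mol)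
    catalyst intermediate C ⇌ free catalyst + product (K = 0.0136 M, k = 438 /s, Ea = 62.0 kJ/mol, ΔH = 29.0 kJ/mol)
    partner → decomposed reagent (k = 0.0107 /s, Ea = 98.0 kJ/mol)
    (constants at 80 °C)

Ochre ends higher, at 57.9% against 25.5% for blue. Blue falls below our 30.9%, with 0.29% of its partner left, and 3.41 mM of decomposed reagent stands beside 3.57 mM of by-product. Now take a neighbouring flask, blue with 4.2 mM of partner. We keep τ, since the assumed rate follows the partner left. Its ceiling is 30.0%, so P = 18.5%. That flask gives 18.0%, with 0.075% of its partner left, 1.68 mM of decomposed reagent and 2.52 mM of by-product.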